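The nine-membered ring (C1–C9) is closed last, at C6=C7, on a finished dihydropyran–trione. Ring-closing metathesis of diene 29 joins the C5 vinyl group to the C8 acryloyl group and gives Z-enone 30 in one operation, with loss of ethylene and no new stereocentre. The step exploits the trans-diequatorial, hence gauche, C4–C3 and C5–C6 bonds on the pyran ring (O, C4, C5, C1′ and two trione carbons) and the trans-1,2-disubstituted cyclobutane (C1, C9, C10, C11), which hold both alkenes within reach. Precursor 29 already carries all five stereocentres; it comes from a [2+2] photoadduct, a Sharpless epoxide opened by a vinyl cuprate, and reductive alkylation–cyclodehydration of the acyl trione.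

Key step: step 17

Remark on labels: terpenoid atoms carry caryophyllane numbers (C1/C9 cyclobutane fusion, C4 the O-bearing quaternary carbon, C5 its CH neighbour, C8 the carbonyl/methylene carbon); C1′ is the pyran CH2. The acyl triketone is written as the enol chelated to the acyl carbonyl. Diene 29 and enone 30 have the target's configuration at C1, C4, C5 and C9; the CIP descriptor at C5 changes along the route only because substituent priorities change.

Assumption: the chiral Lewis acid of step 3 is used as the enantiomer that delivers the (1R,6R) photoadduct.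

Step 1
Reactants: 1 (S)-2-methylbutanoic acid; 2 phloroglucinol
Product: 4 (2S)-2-methyl-1-(2,4,6-trihydroxyphenyl)butan-1-one, via (2S)-2-methylbutanoyl chloride 3 (not isolated)
Conditions: (COCl)2, DMF (cat.), CH2Cl2, 0 °C → rt; then 2, AlCl3, CH2Cl2–MeNO2, 0 °C → rt
Reagents that add atoms: none
Why: Friedel–Crafts C-acylation of the symmetrical triol by the acid chloride made in situ should stop at the mono-ketone (the acyl group deactivates the ring), and without base at or below room temperature the acyl α-centre is not enolised, so (S) is carried over.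

Step 2
Reactants: 4 (2S)-2-methyl-1-(2,4,6-trihydroxyphenyl)butan-1-one
Product: 5 3,5-dihydroxy-6,6-dimethyl-2-[(2S)-2-methylbutanoyl]cyclohexa-2,4-dien-1-one (enol form of the 2-acyl-4,4-dimethylcyclohexane-1,3,5-trione)
Conditions: MeI (2.2 equiv), NaOMe, MeOH, 0 °C → rt
Reagents that add atoms: iodomethane, CI
Why: Dearomatising double C-methylation of the acylphloroglucinol phenoxide puts both methyl groups on one ring carbon; the product is separable from mono- and trimethylated material, and the acyl α-CH of the polyanion is not deprotonated.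

Step 3
Reactants: 6 cyclohex-2-en-1-one; 7 isobutylene
Product: 9 cis-fused (1R,6R)-7,7-dimethylbicyclo[4.2.0]octan-2-one, via trans-fused (1S,6R)-7,7-dimethylbicyclo[4.2.0]octan-2-one 8 (not isolated)
Conditions: hν (366 nm), AlBr3-activated chiral oxazaborolidine (0.5 equiv), CH2Cl2, −75 °C; then basic Al2O3
Reagents that add atoms: none
Why: Enantioselective enone–alkene [2+2] photocycloaddition: the Lewis-acid-bound enone adds isobutylene head-to-tail (CMe2 on the β-carbon) on the face left open by the oxazaborolidine, which sets C6, and the α-centre C1 is then equilibrated on alumina to the unstrained cis fusion.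

Step 4
Reactants: 9 cis-fused (1R,6R)-7,7-dimethylbicyclo[4.2.0]octan-2-one
Product: 10 trimethyl{[(1R,6R)-7,7-dimethylbicyclo[4.2.0]oct-2-en-2-yl]oxy}silane
Conditions: LDA, THF, −78 °C; TMSCl
Reagents that add atoms: chlorotrimethylsilane, C[Si](C)(C)Cl
Why: Kinetic deprotonation takes the unhindered C3 methylene and not the ring-fusion methine, and O-silylation fixes the Δ2,3 enolate as the silyl enol ether without touching C1 or C6.

Step 5
Reactants: 10 trimethyl{[(1R,6R)-7,7-dimethylbicyclo[4.2.0]oct-2-en-2-yl]oxy}silane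
Product: 12 methyl (1R,2R)-3,3-dimethyl-2-(3-oxopropyl)cyclobutane-1-carboxylate (cis), via (1R,2R)-3,3-dimethyl-2-(3-oxopropyl)cyclobutane-1-carboxylic acid 11 (not isolated)
Conditions: O3, CH2Cl2–MeOH, −78 °C; Me2S; then TMSCHN2, PhMe–MeOH, 0 °C
Reagents that add atoms: ozone, [O-][O+]=O; trimethylsilyldiazomethane, C[Si](C)(C)C=[N+]=[N-]
Why: Ozonolysis of the silyl enol ether cleaves C2=C3 to the acid on the cyclobutane carbon and the chain aldehyde, and diazoalkane esterification of the acid is much faster than any reaction at the aldehyde; no stereocentre is involved.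

Step 6
Reactants: 12 methyl (1R,2R)-3,3-dimethyl-2-(3-oxopropyl)cyclobutane-1-carboxylate
Product: 14 methyl (1S,2R)-2-(but-3-yn-1-yl)-3,3-dimethylcyclobutane-1-carboxylate (trans), via methyl (1R,2R)-2-(but-3-yn-1-yl)-3,3-dimethylcyclobutane-1-carboxylate 13 (not isolated)
Conditions: dimethyl (1-diazo-2-oxopropyl)phosphonate, K2CO3, MeOH, 0 °C → rt; then NaOMe (0.3 equiv), MeOH, 50 °C
Reagents that add atoms: dimethyl (1-diazo-2-oxopropyl)phosphonate, CC(=O)C(=[N+]=[N-])P(=O)(OC)OC
Why: Seyferth–Gilbert homologation (Ohira–Bestmann reagent) turns the aldehyde into the terminal alkyne, and methoxide then equilibrates the centre α to the ester to the thermodynamically preferred trans-1,2-disubstituted cyclobutane, the C2 centre being unable to epimerise.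

Step 7
Reactants: 14 methyl (1S,2R)-2-(but-3-yn-1-yl)-3,3-dimethylcyclobutane-1-carboxylate
Product: 16 methyl (1S,2R)-2-[(3E)-5-hydroxy-3-methylpent-3-en-1-yl]-3,3-dimethylcyclobutane-1-carboxylate, via methyl (1S,2R)-2-[(3E)-4-(dimethylalumanyl)-3-methylbut-3-en-1-yl]-3,3-dimethylcyclobutane-1-carboxylate 15 (not isolated)
Conditions: Me3Al, Cp2ZrCl2 (0.3 equiv), CH2Cl2, 0 °C → rt; evaporate; n-BuLi, THF–hexane, −78 °C; (CH2O)n, −78 °C → rt; aq. HCl
Reagents that add atoms: trimethylaluminium, C[Al](C)C; paraformaldehyde (as formaldehyde), C=O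
Why: Negishi zirconium-catalysed carboalumination adds Me–Al syn across the alkyne with methyl on the internal carbon, and the derived alkenylalanate transfers the alkenyl group to formaldehyde with retention, which fixes the E geometry; Me3Al and the alanate should not add to the hindered methyl ester at these temperatures.

Step 8
Reactants: 16 methyl (1S,2R)-2-[(3E)-5-hydroxy-3-methylpent-3-en-1-yl]-3,3-dimethylcyclobutane-1-carboxylate
Product: 17 methyl (1S,2R)-2-{2-[(2S,3S)-3-(hydroxymethyl)-2-methyloxiran-2-yl]ethyl}-3,3-dimethylcyclobutane-1-carboxylate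
Conditions: Ti(Oi-Pr)4, L-(+)-diethyl tartrate, t-BuOOH, 4 Å MS, CH2Cl2, −20 °C
Reagents that add atoms: tert-butyl hydroperoxide, CC(C)(C)OO
Why: Sharpless asymmetric epoxidation: the titanium–(+)-tartrate complex delivers oxygen to one face of the E-allylic alcohol under reagent control, independent of the remote cyclobutane, which sets C4 (and C5 provisionally).

Step 9
Reactants: 17 methyl (1S,2R)-2-{2-[(2S,3S)-3-(hydroxymethyl)-2-methyloxiran-2-yl]ethyl}-3,3-dimethylcyclobutane-1-carboxylate
Product: 18 methyl (1S,2R)-2-[(3S,4R)-3-hydroxy-4-(hydroxymethyl)-3-methylhex-5-en-1-yl]-3,3-dimethylcyclobutane-1-carboxylate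
Conditions: CH2=CHMgBr (4 equiv), CuI (0.3 equiv), THF–Et2O, −40 → −20 °C; aq. NH4Cl
Reagents that add atoms: vinylmagnesium bromide, C=C[Mg]Br
Why: Copper-catalysed Grignard opening of the 2,3-epoxy alcohol: vinyl attacks the secondary epoxide carbon C5 by SN2 with inversion because the other carbon is quaternary, which sets C5 and leaves the tertiary C4–O bond intact; the hindered ester should survive at this temperature.

Step 10
Reactants: 18 methyl (1S,2R)-2-[(3S,4R)-3-hydroxy-4-(hydroxymethyl)-3-methylhex-5-en-1-yl]-3,3-dimethylcyclobutane-1-carboxylate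
Product: 19 methyl (1S,2R)-2-[(3S,4R)-3-hydroxy-4-(hydroxymethyl)-3-methyl-6-(phenylsulfanyl)hexyl]-3,3-dimethylcyclobutane-1-carboxylate
Conditions: PhSH, AIBN (cat.), PhMe, 80 °C
Reagents that add atoms: thiophenol, Sc1ccccc1
Why: Radical thiol–ene hydrothiolation adds the thiyl radical to the terminal vinyl carbon (anti-Markovnikov) and masks the vinyl group, so that C5 is no longer allylic when C1′ becomes an aldehyde.

Step 11
Reactants: 19 methyl (1S,2R)-2-[(3S,4R)-3-hydroxy-4-(hydroxymethyl)-3-methyl-6-(phenylsulfanyl)hexyl]-3,3-dimethylcyclobutane-1-carboxylate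
Product: 20 methyl (1S,2R)-3,3-dimethyl-2-[(3S,4R)-3-methyl-6-(phenylsulfanyl)-3-(triethylsilyloxy)-4-(triethylsilyloxymethyl)hexyl]cyclobutane-1-carboxylate
Conditions: TESOTf (2.5 equiv), 2,6-lutidine, CH2Cl2, −78 → 0 °C
Reagents that add atoms: triethylsilyl trifluoromethanesulfonate, CC[Si](CC)(CC)OS(=O)(=O)C(F)(F)F
Why: Silyl triflate/lutidine silylates both hydroxyls, the tertiary one so that the later β-oxy aldehyde cannot undergo retro-aldol cleavage or dehydration.

Step 12
Reactants: 20 methyl (1S,2R)-3,3-dimethyl-2-[(3S,4R)-3-methyl-6-(phenylsulfanyl)-3-(triethylsilyloxy)-4-(triethylsilyloxymethyl)hexyl]cyclobutane-1-carboxylate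
Product: 21 methyl (1S,2R)-2-[(3S,4S)-4-formyl-3-methyl-6-(phenylsulfanyl)-3-(triethylsilyloxy)hexyl]-3,3-dimethylcyclobutane-1-carboxylate
Conditions: (COCl)2, DMSO, CH2Cl2, −78 → −40 °C; Et3N, −78 → 0 °C
Reagents that add atoms: none
Why: Swern conditions cleave the primary triethylsilyl ether in situ and oxidise it to the aldehyde, while the hindered tertiary silyl ether and the aryl sulfide are inert; the amine is added cold to keep the α-centre C5 intact.

Step 13
Reactants: 21 methyl (1S,2R)-2-[(3S,4S)-4-formyl-3-methyl-6-(phenylsulfanyl)-3-(triethylsilyloxy)hexyl]-3,3-dimethylcyclobutane-1-carboxylate; 5 3,5-dihydroxy-6,6-dimethyl-2-[(2S)-2-methylbutanoyl]cyclohexa-2,4-dien-1-one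
Product: 25 methyl (1S,2R)-2-{2-[(2S,3S)-5-hydroxy-2,8,8-trimethyl-6-[(2S)-2-methylbutanoyl]-7-oxo-3-[2-(phenylsulfanyl)ethyl]-3,4,7,8-tetrahydro-2H-chromen-2-yl]ethyl}-3,3-dimethylcyclobutane-1-carboxylate, via alkylidene trione (Knoevenagel adduct) 22 (not isolated), via C-alkylated trione tertiary silyl ether 23 (not isolated), via C-alkylated trione tertiary alcohol 24 (not isolated)
Conditions: Hantzsch ester (1.2 equiv), L-proline (10 mol %), CH2Cl2, rt; then CSA (2 equiv), MeOH, rt → 40 °C
Reagents that add atoms: none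
Why: Three-component reductive alkylation (Knoevenagel condensation at the only CH of the trione, then hydride transfer from the Hantzsch ester to the alkylidene trione) forms the C1′–C(sp2) bond before C5 can equilibrate, and acid then removes the tertiary silyl group and closes the pyran by hemiketalisation–dehydration at the ketone flanked by CMe2 (the other carbonyl is tied up in the acyl chelate), so the C4–O bond is never broken and C4 is retained.

Step 14
Reactants: 25 methyl (1S,2R)-2-{2-[(2S,3S)-5-hydroxy-2,8,8-trimethyl-6-[(2S)-2-methylbutanoyl]-7-oxo-3-[2-(phenylsulfanyl)ethyl]-3,4,7,8-tetrahydro-2H-chromen-2-yl]ethyl}-3,3-dimethylcyclobutane-1-carboxylate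
Product: 27 methyl (1S,2R)-2-{2-[(2S,3S)-3-ethenyl-5-hydroxy-2,8,8-trimethyl-6-[(2S)-2-methylbutanoyl]-7-oxo-3,4,7,8-tetrahydro-2H-chromen-2-yl]ethyl}-3,3-dimethylcyclobutane-1-carboxylate, via the phenyl sulfoxide of 25 26 (not isolated)
Conditions: NaIO4, MeOH–H2O, 0 °C → rt; then PhMe, NaHCO3, 110 °C
Reagents that add atoms: none
Why: Periodate oxidises only the sulfide, and thermal syn-elimination of the sulfoxide can take only a C6 hydrogen, which regenerates the C5 vinyl group without touching C5.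

Step 15
Reactants: 27 methyl (1S,2R)-2-{2-[(2S,3S)-3-ethenyl-5-hydroxy-2,8,8-trimethyl-6-[(2S)-2-methylbutanoyl]-7-oxo-3,4,7,8-tetrahydro-2H-chromen-2-yl]ethyl}-3,3-dimethylcyclobutane-1-carboxylate
Product: 28 (1S,2R)-2-{2-[(2S,3S)-3-ethenyl-5-hydroxy-2,8,8-trimethyl-6-[(2S)-2-methylbutanoyl]-7-oxo-3,4,7,8-tetrahydro-2H-chromen-2-yl]ethyl}-N-methoxy-N,3,3-trimethylcyclobutane-1-carboxamide
Conditions: MeNHOMe·HCl, i-PrMgCl, THF, −20 → 0 °C
Reagents that add atoms: N,O-dimethylhydroxylamine hydrochloride, CNOC.Cl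
Why: The magnesium amide of N,O-dimethylhydroxylamine converts the methyl ester into the Weinreb amide; the triketone is protected as its magnesium enolate (its acyl α-CH is not deprotonated a second time) and the trans ester centre is already the thermodynamic one.

Step 16
Reactants: 28 (1S,2R)-2-{2-[(2S,3S)-3-ethenyl-5-hydroxy-2,8,8-trimethyl-6-[(2S)-2-methylbutanoyl]-7-oxo-3,4,7,8-tetrahydro-2H-chromen-2-yl]ethyl}-N-methoxy-N,3,3-trimethylcyclobutane-1-carboxamide
Product: 29 (2S,3S)-2-{2-[(1R,4S)-2,2-dimethyl-4-(prop-2-enoyl)cyclobutyl]ethyl}-3-ethenyl-5-hydroxy-2,8,8-trimethyl-6-[(2S)-2-methylbutanoyl]-3,4-dihydro-2H-chromen-7(8H)-one (metathesis precursor)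
Conditions: CH2=CHMgBr (3.5 equiv), THF, −78 → 0 °C; inverse quench into cold aq. NH4Cl
Reagents that add atoms: vinylmagnesium bromide, C=C[Mg]Br
Why: Grignard addition to the Weinreb amide stops at the chelated tetrahedral adduct and gives the vinyl ketone on quench, the enolate-protected triketone being inert; the cold inverse quench keeps the liberated amine from adding to the enone.

Step 17
Reactants: 29 (2S,3S)-2-{2-[(1R,4S)-2,2-dimethyl-4-(prop-2-enoyl)cyclobutyl]ethyl}-3-ethenyl-5-hydroxy-2,8,8-trimethyl-6-[(2S)-2-methylbutanoyl]-3,4-dihydro-2H-chromen-7(8H)-one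
Product: 30 (Z)-enone, the (1R,4S,5S,9S)-6,7-didehydro-13-nor-8-oxo derivative of 32 (trans-fused cyclobutane/nine-membered ring with cis C6=C7 and C8=O; pyran and acyl trione as in 32)
Conditions: Hoveyda–Grubbs II (10 mol %), 1,4-benzoquinone (20 mol %), PhMe (1 mM), 80 °C, Ar purge
Reagents that add atoms: none
Why: Ring-closing olefin metathesis: the ruthenium alkylidene loads on the electron-neutral C5 vinyl group, undergoes [2+2] cycloaddition with the acryloyl alkene and cycloreversion, and releases ethylene with formation of C6=C7. The closest known reaction type is enone-forming ring-closing metathesis of dienes with one vinyl ketone or acrylate terminus, including closures of eight- and nine-membered carbocycles held by a cyclic constraint. The nine-membered ring (C1–C9) closes by intramolecular metathesis onto the C7 terminus, and only the Z enone can be accommodated in it. No stereocentre is formed; C1, C4, C5 and C9 are spectators. The step needs cyclisation to outrun oligomerisation: high dilution, the gauche trans-diequatorial C4–C3/C5–C6 bonds on the pyran and the trans cyclobutane bring the alkene termini together, and the electron-poor acryloyl end resists homodimerisation. C9 should not epimerise because the conditions are neutral, and benzoquinone suppresses ruthenium hydride alkene migration.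

Step 18
Reactants: 30 (Z)-enone
Product: 31 (1R,4S,5R,9S)-13-nor-8-oxo derivative of 32 (saturated C8 ketone)
Conditions: H2 (1 atm), Pd/C, EtOAc, rt
Reagents that add atoms: none
Why: Heterogeneous hydrogenation saturates the cis-disubstituted enone C6=C7 bond, the only unhindered C=C left; the tetrasubstituted push–pull enol and enol ether bonds of the trione and the ketones are not reduced, and no stereocentre is affected.

Step 19
Reactants: 31 saturated C8 ketone
Product: 32 target, (1R,4S,5R,9S)-configured caryophyllane-type adduct with 8(13)-methylene, dihydropyran (O on C4, C1′ on C5) and 5-hydroxy-8,8-dimethyl-6-[(2S)-2-methylbutanoyl]cyclohexadien-7-one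
Conditions: Ph3PCH3Br (5 equiv), KOt-Bu (4.8 equiv), THF, 0 → 45 °C; aq. NH4Cl
Reagents that add atoms: methyltriphenylphosphonium bromide, C[P+](c1ccccc1)(c1ccccc1)c1ccccc1.[Br-]
Why: Wittig methylenation of the C8 ketone with excess ylide (one equivalent deprotonates the enol, and the resulting triketonate is inert to the ylide); the trans 4/9 fusion at C9 is the thermodynamic one, so the α-centre is not lost.

Compound list
1 | (S)-2-methylbutanoic acid | CC[C@H](C)C(=O)O | starting material
2 | phloroglucinol | Oc1cc(O)cc(O)c1 | starting material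
3 | (2S)-2-methylbutanoyl chloride | CC[C@H](C)C(=O)Cl | intermediate (not isolated)
4 | (2S)-2-methyl-1-(2,4,6-trihydroxyphenyl)butan-1-one | CC[C@H](C)C(=O)c1c(O)cc(O)cc1O | intermediate
5 | 3,5-dihydroxy-6,6-dimethyl-2-[(2S)-2-methylbutanoyl]cyclohexa-2,4-dien-1-one (acyl trione) | CC[C@H](C)C(=O)C1=C(O)C=C(O)C(C)(C)C1=O | intermediate
6 | cyclohex-2-en-1-one | O=C1C=CCCC1 | starting material
7 | isobutylene | C=C(C)C | starting material
8 | trans-fused (1S,6R)-7,7-dimethylbicyclo[4.2.0]octan-2-one | O=C1CCC[C@@H]2[C@@H]1CC2(C)C | intermediate (not isolated)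
9 | cis-fused (1R,6R)-7,7-dimethylbicyclo[4.2.0]octan-2-one | O=C1CCC[C@@H]2[C@H]1CC2(C)C | intermediate
10 | trimethyl{[(1R,6R)-7,7-dimethylbicyclo[4.2.0]oct-2-en-2-yl]oxy}silane | C[Si](C)(C)OC1=CCC[C@@H]2[C@H]1CC2(C)C | intermediate
11 | (1R,2R)-3,3-dimethyl-2-(3-oxopropyl)cyclobutane-1-carboxylic acid | OC(=O)[C@@H]1CC(C)(C)[C@@H]1CCC=O | intermediate (not isolated)
12 | methyl (1R,2R)-3,3-dimethyl-2-(3-oxopropyl)cyclobutane-1-carboxylate | COC(=O)[C@@H]1CC(C)(C)[C@@H]1CCC=O | intermediate
13 | methyl (1R,2R)-2-(but-3-yn-1-yl)-3,3-dimethylcyclobutane-1-carboxylate | COC(=O)[C@@H]1CC(C)(C)[C@@H]1CCC#C | intermediate (not isolated)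
14 | methyl (1S,2R)-2-(but-3-yn-1-yl)-3,3-dimethylcyclobutane-1-carboxylate | COC(=O)[C@H]1CC(C)(C)[C@@H]1CCC#C | intermediate
15 | methyl (1S,2R)-2-[(3E)-4-(dimethylalumanyl)-3-methylbut-3-en-1-yl]-3,3-dimethylcyclobutane-1-carboxylate | COC(=O)[C@H]1CC(C)(C)[C@@H]1CC/C(C)=C/[Al](C)C | intermediate (not isolated)
16 | methyl (1S,2R)-2-[(3E)-5-hydroxy-3-methylpent-3-en-1-yl]-3,3-dimethylcyclobutane-1-carboxylate | COC(=O)[C@H]1CC(C)(C)[C@@H]1CC/C(C)=C/CO | intermediate
17 | methyl (1S,2R)-2-{2-[(2S,3S)-3-(hydroxymethyl)-2-methyloxiran-2-yl]ethyl}-3,3-dimethylcyclobutane-1-carboxylate | COC(=O)[C@H]1CC(C)(C)[C@@H]1CC[C@]2(C)O[C@H]2CO | intermediate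
18 | methyl (1S,2R)-2-[(3S,4R)-3-hydroxy-4-(hydroxymethyl)-3-methylhex-5-en-1-yl]-3,3-dimethylcyclobutane-1-carboxylate | COC(=O)[C@H]1CC(C)(C)[C@@H]1CC[C@](C)(O)[C@@H](CO)C=C | intermediate
19 | methyl (1S,2R)-2-[(3S,4R)-3-hydroxy-4-(hydroxymethyl)-3-methyl-6-(phenylsulfanyl)hexyl]-3,3-dimethylcyclobutane-1-carboxylate | COC(=O)[C@H]1CC(C)(C)[C@@H]1CC[C@](C)(O)[C@@H](CO)CCSc2ccccc2 | intermediate
20 | bis(triethylsilyl) ether of 19 | COC(=O)[C@H]1CC(C)(C)[C@@H]1CC[C@](C)(O[Si](CC)(CC)CC)[C@@H](CO[Si](CC)(CC)CC)CCSc2ccccc2 | intermediate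
21 | methyl (1S,2R)-2-[(3S,4S)-4-formyl-3-methyl-6-(phenylsulfanyl)-3-(triethylsilyloxy)hexyl]-3,3-dimethylcyclobutane-1-carboxylate | COC(=O)[C@H]1CC(C)(C)[C@@H]1CC[C@](C)(O[Si](CC)(CC)CC)[C@@H](C=O)CCSc2ccccc2 | intermediate
22 | alkylidene trione: 21 with CHO replaced by CH=C(ring carbon between the two carbonyls of 5) | COC(=O)[C@H]1CC(C)(C)[C@@H]1CC[C@](C)(O[Si](CC)(CC)CC)[C@@H](C=C2C(=O)C(C)(C)C(=O)C(C(=O)[C@@H](C)CC)=C2O)CCSc3ccccc3 | intermediate (not isolated)
23 | C-alkylated trione, tertiary triethylsilyl ether (CH2 link between C5 and the trione ring) | COC(=O)[C@H]1CC(C)(C)[C@@H]1CC[C@](C)(O[Si](CC)(CC)CC)[C@@H](CC2=C(O)C(C)(C)C(=O)C(C(=O)[C@@H](C)CC)=C2O)CCSc3ccccc3 | intermediate (not isolated)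
24 | C-alkylated trione, free tertiary alcohol | COC(=O)[C@H]1CC(C)(C)[C@@H]1CC[C@](C)(O)[C@@H](CC2=C(O)C(C)(C)C(=O)C(C(=O)[C@@H](C)CC)=C2O)CCSc3ccccc3 | intermediate (not isolated)
25 | methyl (1S,2R)-2-{2-[(2S,3S)-5-hydroxy-2,8,8-trimethyl-6-[(2S)-2-methylbutanoyl]-7-oxo-3-[2-(phenylsulfanyl)ethyl]-3,4,7,8-tetrahydro-2H-chromen-2-yl]ethyl}-3,3-dimethylcyclobutane-1-carboxylate | c1ccccc1SCC[C@@H]2CC3=C(O[C@@]2(C)CC[C@@H]4[C@@H](C(=O)OC)CC4(C)C)C(C)(C)C(=O)C(C(=O)[C@@H](C)CC)=C3O | intermediate
26 | phenyl sulfoxide of 25 (both S-epimers) | O=S(c1ccccc1)CC[C@@H]2CC3=C(O[C@@]2(C)CC[C@@H]4[C@@H](C(=O)OC)CC4(C)C)C(C)(C)C(=O)C(C(=O)[C@@H](C)CC)=C3O | intermediate (not isolated)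
27 | methyl (1S,2R)-2-{2-[(2S,3S)-3-ethenyl-5-hydroxy-2,8,8-trimethyl-6-[(2S)-2-methylbutanoyl]-7-oxo-3,4,7,8-tetrahydro-2H-chromen-2-yl]ethyl}-3,3-dimethylcyclobutane-1-carboxylate | C=C[C@@H]1CC2=C(O[C@@]1(C)CC[C@@H]1[C@@H](C(=O)OC)CC1(C)C)C(C)(C)C(=O)C(C(=O)[C@@H](C)CC)=C2O | intermediate
28 | N-methoxy-N-methyl amide of 27 | C=C[C@@H]1CC2=C(O[C@@]1(C)CC[C@@H]1[C@@H](C(=O)N(C)OC)CC1(C)C)C(C)(C)C(=O)C(C(=O)[C@@H](C)CC)=C2O | intermediate
29 | (2S,3S)-2-{2-[(1R,4S)-2,2-dimethyl-4-(prop-2-enoyl)cyclobutyl]ethyl}-3-ethenyl-5-hydroxy-2,8,8-trimethyl-6-[(2S)-2-methylbutanoyl]-3,4-dihydro-2H-chromen-7(8H)-one | C=C[C@@H]1CC2=C(O[C@@]1(C)CC[C@@H]1[C@@H](C(=O)C=C)CC1(C)C)C(C)(C)C(=O)C(C(=O)[C@@H](C)CC)=C2O | intermediate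
30 | (Z)-enone, (1R,4S,5S,9S)-6,7-didehydro-13-nor-8-oxo derivative of 32 | O=C1/C=C\[C@@H]2CC3=C(O[C@@]2(C)CC[C@@H]2[C@@H]1CC2(C)C)C(C)(C)C(=O)C(C(=O)[C@@H](C)CC)=C3O | intermediate
31 | (1R,4S,5R,9S)-13-nor-8-oxo derivative of 32 | O=C1CC[C@@H]2CC3=C(O[C@@]2(C)CC[C@@H]2[C@@H]1CC2(C)C)C(C)(C)C(=O)C(C(=O)[C@@H](C)CC)=C3O | intermediate
32 | target (1R,4S,5R,9S; acyl chain S) | C=C1CC[C@@H]2CC3=C(O[C@@]2(C)CC[C@@H]2[C@@H]1CC2(C)C)C(C)(C)C(=O)C(C(=O)[C@@H](C)CC)=C3O | target

Total step count: 19. Longest linear sequence: 17 steps (6 → 32, steps 3–19); steps 1–2 supply trione 5.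

Steps most likely to fail

1. Step 17 (ring-closing metathesis). The ruthenium alkylidene formed at the C5 vinyl group may be held as a chelate by the C8 carbonyl or the enolised triketone, or intermolecular metathesis through the acryloyl end may outrun closure of the strained ring. The fallback sets out from 29: Luche reduction (NaBH4, CeCl3·7H2O, MeOH, −40 °C) should give the C8 allylic alcohol F1 as a mixture of carbinol epimers. Ring-closing metathesis of this electronically unbiased diene (Grubbs II, CH2Cl2, 40 °C, 1 mM) should give the (Z)-cyclononenol F2. Oxidation of the allylic alcohol (MnO2, CH2Cl2) returns to the route at 30.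

2. Step 13 (reductive alkylation and pyran closure). C5 may epimerise through the enamine or through tautomerisation of the alkylidene trione, or the condensation may stall at the hindered aldehyde. The fallback sets out from 19 and keeps C1′ at the alcohol oxidation level, so that C5 cannot epimerise: I2, PPh3 and imidazole (CH2Cl2, 0 °C) should convert the primary alcohol selectively into the primary iodide F3. C-Alkylation of the disodium salt of 5 (NaH, DMSO, 50 °C) with F3 should give 24, which is closed with CSA in MeOH as in step 13; the route is rejoined at 25.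

3. Step 3 (enantioselective photocycloaddition). Facial selectivity may be poor because of uncatalysed background excitation, or head-to-head addition may compete. The fallback sets out from 6 and 7: uncatalysed irradiation (350 nm, CH2Cl2, −70 °C) should give the racemic trans-fused ketone F4, which basic alumina equilibrates to the racemic cis-fused ketone F5. Resolution of F5 by preparative chromatography on a chiral stationary phase gives the (1R,6R) enantiomer, which is 9.

Further compounds
F1 | step 17 | (2S,3S)-3-ethenyl-5-hydroxy-2-{2-[(1R,4S)-4-(1-hydroxyprop-2-en-1-yl)-2,2-dimethylcyclobutyl]ethyl}-2,8,8-trimethyl-6-[(2S)-2-methylbutanoyl]-3,4-dihydro-2H-chromen-7(8H)-one (carbinol epimers) | C=C[C@@H]1CC2=C(O[C@@]1(C)CC[C@@H]1[C@@H](C(O)C=C)CC1(C)C)C(C)(C)C(=O)C(C(=O)[C@@H](C)CC)=C2O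
F2 | step 17 | (Z)-cyclononenol, the 8-hydroxy analogue of 30 (carbinol epimers) | OC1/C=C\[C@@H]2CC3=C(O[C@@]2(C)CC[C@@H]2[C@@H]1CC2(C)C)C(C)(C)C(=O)C(C(=O)[C@@H](C)CC)=C3O
F3 | step 13 | methyl (1S,2R)-2-[(3S,4S)-3-hydroxy-4-(iodomethyl)-3-methyl-6-(phenylsulfanyl)hexyl]-3,3-dimethylcyclobutane-1-carboxylate | COC(=O)[C@H]1CC(C)(C)[C@@H]1CC[C@](C)(O)[C@@H](CI)CCSc2ccccc2
F4 | step 3 | racemic trans-fused 7,7-dimethylbicyclo[4.2.0]octan-2-one (both enantiomers) | O=C1CCC[C@@H]2[C@@H]1CC2(C)C.O=C1CCC[C@H]2[C@H]1CC2(C)C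
F5 | step 3 | racemic cis-fused 7,7-dimethylbicyclo[4.2.0]octan-2-one (both enantiomers) | O=C1CCC[C@@H]2[C@H]1CC2(C)C.O=C1CCC[C@H]2[C@@H]1CC2(C)C
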